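**Retrosynthetic overview**
1. Target 20 ⇐ acylation of the C4 hydroxyl and desilylation of hydroazulene diol 18 ⇐ hydroxyl-directed reduction of hydroazulen-4-one 17.
2. Key step: 17 ⇐ cis-decalin hydroxy mesylate 16 by a semipinacol 1,2-shift (C8a moves from C4a to C5). Ring A contracts 6→5, ring B expands 6→7, and the trans ring fusion is fixed.
3. 16 ⇐ all-cis triol 15 ⇐ hydroxyl-directed dihydroxylation of 14 ⇐ hydroxyl-directed 1,3-anti reduction and silylation of decalin enone 12.
4. Ring B of 12 ⇐ intramolecular vinylogous aldol of senecioyl enone 11 ⇐ acetyl group of 7 + acetone.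
5. Ring A (7) ⇐ new enantioselective desymmetrising aldol condensation of triketone 5 ⇐ Michael addition of 3 to 4. Ring order: ring A, ring B, then 6-6 → 5-7.

Assumption: the diamine enantiomer for the new catalytic step 3 is chosen to deliver the (R)-enone 7.

Locants: naphthalene numbering for 12–16, azulene numbering for 17–20.

Step 1
Reactants: 1 anisole
Product: 2 4-methoxybenzoyl chloride
Conditions: (COCl)2 (1.5 equiv), AlCl3 (1.1 equiv), CH2Cl2, −10 → 0 °C; distillation
Reagents that add atoms: oxalyl chloride, O=C(Cl)C(=O)Cl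
Why: Friedel–Crafts chlorocarbonylation, in which the chlorooxalyl cation loses CO and the chlorocarbonyl cation attacks anisole para to the methoxy group.

Step 2
Reactants: 3 3-methylpentane-2,4-dione; 4 4-methylpent-1-en-3-one
Product: 5 3-acetyl-3,7-dimethyloctane-2,6-dione
Conditions: FeCl3·6H2O (2 mol %), neat, 23 °C
Reagents that add atoms: none
Why: Michael addition of the iron-chelated 1,3-diketonate to the vinyl ketone under neutral conditions (no retro-Claisen), giving the prochiral fully substituted carbon with two enantiotopic acetyl groups.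

Step 3
Reactants: 5 3-acetyl-3,7-dimethyloctane-2,6-dione
Product: 7 (R)-6-acetyl-6-methyl-3-(propan-2-yl)cyclohex-2-en-1-one, via aldol ketol 6 (not isolated)
Conditions: N1,N1-diethyl-3,3-dimethylbutane-1,2-diamine·CF3SO3H (10 mol %, the antipode that gives the (R) product), 3-nitrobenzoic acid (10 mol %), toluene, 50 °C, 48 h
Reagents that add atoms: none
Why: Proposed new method: the primary amine forms an enamine reversibly at either enantiotopic acetyl group, and the 6-enolexo aldol onto the side-chain isopropyl ketone (activated by the ammonium N–H in a chair transition state) selects one of them and so sets the quaternary stereocentre; dehydration to the conjugated enone is the only irreversible channel (the other aldol modes give a four-membered ring or a ketol that cannot dehydrate); the closest known reaction type is the Hajos–Parrish–Eder–Sauer–Wiechert amine-catalysed aldol condensation, known for enantiotopic acceptor carbonyls and for 4-substituted heptane-2,6-diones but not for two enantiotopic acetyl donors on a quaternary carbon.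

Step 4
Reactants: 7 (R)-6-acetyl-6-methyl-3-(propan-2-yl)cyclohex-2-en-1-one; 8 acetone
Product: 11 (R)-6-methyl-6-(3-methylbut-2-enoyl)-3-(propan-2-yl)cyclohex-2-en-1-one, via lithium aldolate 9 (not isolated), via tertiary mesylate 10 (not isolated)
Conditions: LiN(i-Pr)2 (1.05 equiv), THF, −78 °C; acetone; then MeSO2Cl, Et3N, −78 → 23 °C
Reagents that add atoms: none
Why: Aldol addition then mesylation and E1cB elimination; the acetyl CH3 is the only α-position (the other α-carbon is quaternary), so the kinetic enolate adds to acetone and the adduct eliminates to the β,β-dimethyl enone without touching the stereocentre.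

Step 5
Reactants: 11 (R)-6-methyl-6-(3-methylbut-2-enoyl)-3-(propan-2-yl)cyclohex-2-en-1-one
Product: 12 (4aS,8aS)-4a-hydroxy-3,8a-dimethyl-6-(propan-2-yl)-4a,7,8,8a-tetrahydronaphthalen-1(4H)-one
Conditions: LiN(i-Pr)2 (1.1 equiv), THF, −78 → −40 °C; H2O
Reagents that add atoms: none
Why: Intramolecular vinylogous aldol (Robinson-type ring closure): γ-deprotonation of the senecioyl ketone gives a dienolate whose γ-carbon adds 1,2 to the ring ketone (α-attack would give a four-membered ring), and attack through the axial acyl arm gives the cis-fused ketol with the 4a-OH cis to the 8a-methyl.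

Step 6
Reactants: 12 (4aS,8aS)-4a-hydroxy-3,8a-dimethyl-6-(propan-2-yl)-4a,7,8,8a-tetrahydronaphthalen-1(4H)-one
Product: 13 (1R,4aS,8aR)-3,8a-dimethyl-6-(propan-2-yl)-1,4,4a,7,8,8a-hexahydronaphthalene-1,4a-diol
Conditions: Me4NBH(OAc)3 (5 equiv), MeCN/AcOH 1:1, −30 °C
Reagents that add atoms: none
Why: Evans–Saksena reduction: the 4a-alkoxy(diacetoxy)borohydride delivers hydride intramolecularly to the face of C1 that carries the 4a-oxygen, so the new hydroxyl is 1,3-anti to the 4a-OH and trans to the angular methyl (the future C8 configuration).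

Step 7
Reactants: 13 (1R,4aS,8aR)-3,8a-dimethyl-6-(propan-2-yl)-1,4,4a,7,8,8a-hexahydronaphthalene-1,4a-diol
Product: 14 (1R,4aS,8aR)-1-{[tert-butyl(dimethyl)silyl]oxy}-3,8a-dimethyl-6-(propan-2-yl)-1,7,8,8a-tetrahydronaphthalen-4a(4H)-ol
Conditions: t-BuMe2SiOTf (1.1 equiv), 2,6-lutidine, CH2Cl2, −78 °C
Reagents that add atoms: tert-butyldimethylsilyl trifluoromethanesulfonate, CC(C)(C)[Si](C)(C)OS(=O)(=O)C(F)(F)F
Why: Silyl ether formation at the secondary allylic alcohol, which reacts much faster than the tertiary ring-fusion alcohol at −78 °C; this removes the second directing hydroxyl and the second secondary alcohol for steps 8, 9 and 11.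

Step 8
Reactants: 14 (1R,4aS,8aR)-1-{[tert-butyl(dimethyl)silyl]oxy}-3,8a-dimethyl-6-(propan-2-yl)-1,7,8,8a-tetrahydronaphthalen-4a(4H)-ol
Product: 15 (1R,4aR,5S,6R,8aR)-1-{[tert-butyl(dimethyl)silyl]oxy}-3,8a-dimethyl-6-(propan-2-yl)-1,4,4a,5,6,7,8,8a-octahydronaphthalene-4a,5,6-triol
Conditions: OsO4 (1.05 equiv), TMEDA (1.1 equiv), CH2Cl2, −78 °C; then aq. Na2SO3, THF, 23 °C
Reagents that add atoms: osmium tetroxide, O=[Os](=O)(=O)=O
Why: Donohoe hydroxyl-directed dihydroxylation: OsO4·TMEDA hydrogen-bonded to the free 4a-OH adds to the allylic C5=C6 alkene from the same (convex) face, giving the all-cis 4a,5,6-triol, while the C2=C3 alkene next to the silyl ether has no directing group.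

Step 9
Reactants: 15 (1R,4aR,5S,6R,8aR)-1-{[tert-butyl(dimethyl)silyl]oxy}-3,8a-dimethyl-6-(propan-2-yl)-1,4,4a,5,6,7,8,8a-octahydronaphthalene-4a,5,6-triol
Product: 17 (3R,3aR,8R,8aS)-8-{[tert-butyl(dimethyl)silyl]oxy}-3-hydroxy-6,8a-dimethyl-3-(propan-2-yl)-2,3,3a,5,8,8a-hexahydroazulen-4(1H)-one, via C5 mesylate 16 (not isolated)
Conditions: MeSO2Cl (1.2 equiv), Et3N, CH2Cl2, −20 °C; then Et3Al (4 equiv), −78 → 0 °C
Reagents that add atoms: none
Why: Tsuchihashi–Suzuki organoaluminium-promoted semipinacol 1,2-shift: in the chair with equatorial isopropyl the equatorial C5 mesylate (the only secondary OH) is antiperiplanar to the C4a–C8a bond, and the fully substituted C8a (a better migrating group than the C7 methylene, which is antiperiplanar on the other side) migrates to C5 with inversion as the 4a-alkoxide becomes the ketone; ring A contracts to the cyclopentane and ring B expands to the cycloheptenone, which sets C3a stereospecifically (H trans to the angular methyl) and leaves C3, C8 and C8a untouched.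

Step 10
Reactants: 17 (3R,3aR,8R,8aS)-8-{[tert-butyl(dimethyl)silyl]oxy}-3-hydroxy-6,8a-dimethyl-3-(propan-2-yl)-2,3,3a,5,8,8a-hexahydroazulen-4(1H)-one
Product: 18 (3R,3aS,4S,8R,8aS)-8-{[tert-butyl(dimethyl)silyl]oxy}-6,8a-dimethyl-3-(propan-2-yl)-1,2,3,3a,4,5,8,8a-octahydroazulene-3,4-diol
Conditions: Me4NBH(OAc)3 (5 equiv), MeCN/AcOH 1:1, −30 °C
Reagents that add atoms: none
Why: Evans–Saksena reduction of the β-hydroxy ketone: hydride is delivered from the boron bound to the tertiary C3 oxygen through a chair six-membered transition state, which places the new C4 hydrogen syn to that oxygen and the C4 hydroxyl 1,3-anti (4S), without epimerising C3a.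

Step 11
Reactants: 18 (3R,3aS,4S,8R,8aS)-8-{[tert-butyl(dimethyl)silyl]oxy}-6,8a-dimethyl-3-(propan-2-yl)-1,2,3,3a,4,5,8,8a-octahydroazulene-3,4-diol; 2 4-methoxybenzoyl chloride
Product: 20 (3R,3aS,4S,8R,8aS)-3,8-dihydroxy-6,8a-dimethyl-3-(propan-2-yl)-1,2,3,3a,4,5,8,8a-octahydroazulen-4-yl 4-methoxybenzoate, via silyl ether ester 19 (not isolated)
Conditions: 2 (1.5 equiv), DMAP (0.3 equiv), Et3N, CH2Cl2, 35 °C; then HF·pyridine, THF, 0 → 23 °C
Reagents that add atoms: none
Why: DMAP-catalysed acylation of the only secondary alcohol (the tertiary C3-OH does not react), then fluoride cleavage of the silyl ether, to which the aryl ester is inert; no stereocentre is touched.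

**Compound list**
1 | anisole | COc1ccccc1 | starting material
2 | 4-methoxybenzoyl chloride | COc1ccc(C(=O)Cl)cc1 | intermediate
3 | 3-methylpentane-2,4-dione | CC(=O)C(C)C(C)=O | starting material
4 | 4-methylpent-1-en-3-one (isopropyl vinyl ketone) | C=CC(=O)C(C)C | starting material
5 | 3-acetyl-3,7-dimethyloctane-2,6-dione | CC(C)C(=O)CCC(C)(C(C)=O)C(C)=O | intermediate
6 | (6R)-6-acetyl-3-hydroxy-6-methyl-3-(propan-2-yl)cyclohexan-1-one (aldol ketol, both C3 epimers) | CC(=O)[C@@]1(C)CCC(O)(C(C)C)CC1=O | intermediate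
7 | (R)-6-acetyl-6-methyl-3-(propan-2-yl)cyclohex-2-en-1-one | CC(=O)[C@@]1(C)CCC(C(C)C)=CC1=O | intermediate
8 | acetone | CC(C)=O | starting material
9 | (R)-6-(3-hydroxy-3-methylbutanoyl)-6-methyl-3-(propan-2-yl)cyclohex-2-en-1-one (formed as its lithium alkoxide) | CC(C)(O)CC(=O)[C@@]1(C)CCC(C(C)C)=CC1=O | intermediate
10 | 2-methyl-4-[(1R)-1-methyl-2-oxo-4-(propan-2-yl)cyclohex-3-en-1-yl]-4-oxobutan-2-yl methanesulfonate | CC(C)(OS(C)(=O)=O)CC(=O)[C@@]1(C)CCC(C(C)C)=CC1=O | intermediate
11 | (R)-6-methyl-6-(3-methylbut-2-enoyl)-3-(propan-2-yl)cyclohex-2-en-1-one | CC(C)=CC(=O)[C@@]1(C)CCC(C(C)C)=CC1=O | intermediate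
12 | (4aS,8aS)-4a-hydroxy-3,8a-dimethyl-6-(propan-2-yl)-4a,7,8,8a-tetrahydronaphthalen-1(4H)-one (cis-fused, OH cis to the angular methyl) | C[C@]12CCC(C(C)C)=C[C@@]1(O)CC(C)=CC2=O | intermediate
13 | (1R,4aS,8aR)-3,8a-dimethyl-6-(propan-2-yl)-1,4,4a,7,8,8a-hexahydronaphthalene-1,4a-diol | C[C@]12CCC(C(C)C)=C[C@@]1(O)CC(C)=C[C@H]2O | intermediate
14 | (1R,4aS,8aR)-1-{[tert-butyl(dimethyl)silyl]oxy}-3,8a-dimethyl-6-(propan-2-yl)-1,7,8,8a-tetrahydronaphthalen-4a(4H)-ol | C[C@]12CCC(C(C)C)=C[C@@]1(O)CC(C)=C[C@H]2O[Si](C)(C)C(C)(C)C | intermediate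
15 | (1R,4aR,5S,6R,8aR)-1-{[tert-butyl(dimethyl)silyl]oxy}-3,8a-dimethyl-6-(propan-2-yl)-1,4,4a,5,6,7,8,8a-octahydronaphthalene-4a,5,6-triol (4a-, 5- and 6-OH and 8a-methyl all on one face) | C[C@]12CC[C@@](O)(C(C)C)[C@H](O)[C@@]1(O)CC(C)=C[C@H]2O[Si](C)(C)C(C)(C)C | intermediate
16 | (1R,4aR,5S,6R,8aR)-1-{[tert-butyl(dimethyl)silyl]oxy}-4a,6-dihydroxy-3,8a-dimethyl-6-(propan-2-yl)-1,4,4a,5,6,7,8,8a-octahydronaphthalen-5-yl methanesulfonate (locants of 15 kept) | C[C@]12CC[C@@](O)(C(C)C)[C@H](OS(C)(=O)=O)[C@@]1(O)CC(C)=C[C@H]2O[Si](C)(C)C(C)(C)C | intermediate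
17 | (3R,3aR,8R,8aS)-8-{[tert-butyl(dimethyl)silyl]oxy}-3-hydroxy-6,8a-dimethyl-3-(propan-2-yl)-2,3,3a,5,8,8a-hexahydroazulen-4(1H)-one (trans-fused) | O=C1CC(C)=C[C@@H](O[Si](C)(C)C(C)(C)C)[C@@]2(C)CC[C@@](O)(C(C)C)[C@H]12 | intermediate
18 | (3R,3aS,4S,8R,8aS)-8-{[tert-butyl(dimethyl)silyl]oxy}-6,8a-dimethyl-3-(propan-2-yl)-1,2,3,3a,4,5,8,8a-octahydroazulene-3,4-diol | O[C@H]1CC(C)=C[C@@H](O[Si](C)(C)C(C)(C)C)[C@@]2(C)CC[C@@](O)(C(C)C)[C@H]12 | intermediate
19 | (3R,3aS,4S,8R,8aS)-8-{[tert-butyl(dimethyl)silyl]oxy}-3-hydroxy-6,8a-dimethyl-3-(propan-2-yl)-1,2,3,3a,4,5,8,8a-octahydroazulen-4-yl 4-methoxybenzoate | COc1ccc(C(=O)O[C@H]2CC(C)=C[C@@H](O[Si](C)(C)C(C)(C)C)[C@@]3(C)CC[C@@](O)(C(C)C)[C@H]23)cc1 | intermediate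
20 | (3R,3aS,4S,8R,8aS)-3,8-dihydroxy-6,8a-dimethyl-3-(propan-2-yl)-1,2,3,3a,4,5,8,8a-octahydroazulen-4-yl 4-methoxybenzoate | COc1ccc(C(=O)O[C@H]2CC(C)=C[C@@H](O)[C@@]3(C)CC[C@@](O)(C(C)C)[C@H]23)cc1 | target

**Step count and risks**
Total steps: 11. Longest linear sequence: 10 (steps 2–11, from 3 and 4 to 20); step 1 is a one-step side branch.

The three steps most likely to fail:

Step 3 (the proposed new step). The desymmetrising aldol condensation may be slow (hindered methyl-ketone enamine, hindered acceptor) or poorly enantioselective. The fallback sets out from 5 and gives up asymmetric catalysis. Triketone 5 is cyclised with pyrrolidine and acetic acid in toluene, an ordinary enamine aldol condensation of a 1,5-diketone, to the racemate: 7 together with its enantiomer (S)-6-acetyl-6-methyl-3-(propan-2-yl)cyclohex-2-en-1-one F1. The enantiomers are separated by preparative supercritical-fluid chromatography on a chiral stationary phase, and the route is re-entered at 7.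

Step 5. The lithium dienolate may react sluggishly, lose water from the ketol to a dienone, or give some trans-fused ketol. The fallback sets out from 11 and replaces the enolate aldol by a Lewis-acid vinylogous Mukaiyama aldol. Soft enolisation of the s-cis senecioyl ketone (t-BuMe2SiOTf, Et3N, CH2Cl2, −78 °C) gives the silyl dienol ether (R)-6-{(1Z)-1-[(tert-butyldimethylsilyl)oxy]-3-methylbuta-1,3-dien-1-yl}-6-methyl-3-(propan-2-yl)cyclohex-2-en-1-one F2. BF3·OEt2 in CH2Cl2 at −78 °C then activates the ring ketone for attack by the γ-carbon, which is the inherent regiochemistry of silyl dienol ethers, and the route comes back at 12.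

Step 8. OsO4·TMEDA may also attack the second trisubstituted alkene or add to the wrong face. The fallback sets out from 14 and installs the cis-diol through an epoxide with overall retention. VO(acac)2 and t-BuOOH epoxidise only the alkene allylic to the free tertiary hydroxyl and syn to it, giving the 5,6-epoxide of 14 with the oxirane on the face of the 4a-hydroxyl F3. LiBr-catalysed insertion of CO2 (bromide opening, then ring closure by the carbonate, a double inversion at C5) gives the cis 5,6-cyclic carbonate of 15 F4. K2CO3 in MeOH frees the all-cis triol, and the route comes back at 15.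

**Further compounds**
F1 | step 3 | (S)-6-acetyl-6-methyl-3-(propan-2-yl)cyclohex-2-en-1-one | CC(=O)[C@]1(C)CCC(C(C)C)=CC1=O
F2 | step 5 | (R)-6-{(1Z)-1-[(tert-butyldimethylsilyl)oxy]-3-methylbuta-1,3-dien-1-yl}-6-methyl-3-(propan-2-yl)cyclohex-2-en-1-one | C=C(C)/C=C(\O[Si](C)(C)C(C)(C)C)[C@@]1(C)CCC(C(C)C)=CC1=O
F3 | step 8 | 5,6-epoxide of 14 with the oxirane oxygen on the face of the 4a-hydroxyl and 8a-methyl | C[C@]12CC[C@]3(C(C)C)O[C@@H]3[C@@]1(O)CC(C)=C[C@H]2O[Si](C)(C)C(C)(C)C
F4 | step 8 | 5,6-cyclic carbonate of 15 | C[C@]12CC[C@]3(C(C)C)OC(=O)O[C@@H]3[C@@]1(O)CC(C)=C[C@H]2O[Si](C)(C)C(C)(C)C
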